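The two outer rings of the target are enolised 2-propionyl-6,6-dimethylcyclohexadienones. The quaternary C6 of each is the only ring atom that keeps that ring from being an aromatic 3-methyl-propionylphloroglucinol; the two inner rings are already aromatic. Taking one methyl off each C6 therefore leads back to a fully aromatic tetramer of four propionylphloroglucinol rings linked by three CH2 bridges, the outer two rings carrying one C-methyl. This tetramer is assembled from methylenebis(flopropione) and two 3-methylflopropione Mannich bases. One final operation, a twofold C-methylation with sodium methoxide and iodomethane at the methyl-bearing end-ring carbons, then forms both C6–CH3 bonds and dearomatises both end rings.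

Key step: step 5

Remark: the terminal rings are drawn as one of several rapidly interconverting enol tautomers; all are treated as the same compound, and the target has no stereocentre.

Step 1
Reactants: 1 2,4,6-trihydroxytoluene; 2 propionyl chloride
Product: 3 1-(2,4,6-trihydroxy-3-methylphenyl)propan-1-one (3-methylflopropione)
Conditions: AlCl3 (3.5 equiv), 2 (1.0 equiv), PhNO2/CH2Cl2, 0 °C to rt; then ice, 1 M HCl
Reagents that add atoms: propionyl chloride CCC(=O)Cl
Why: Friedel–Crafts C-acylation of the strongly activated phloroglucinol ring should take place once at one of the two equivalent free positions, because the chelated aryl ketone–AlCl3 complex formed first is deactivated towards a second acylation.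

Step 2
Reactants: 3 3-methylflopropione; 4 N,N,N',N'-tetramethylmethanediamine
Product: 5 1-{3-[(dimethylamino)methyl]-2,4,6-trihydroxy-5-methylphenyl}propan-1-one (Mannich base)
Conditions: CH2(NMe2)2 (1.2 equiv), EtOH, 0 °C to rt, Ar
Reagents that add atoms: N,N,N',N'-tetramethylmethanediamine CN(C)CN(C)C
Why: Mannich aminomethylation, in which the acidic phenol protonates the aminal to release the dimethylmethyleneiminium ion that attacks the only unsubstituted ring carbon, while the dimethylamine set free keeps the product as the amine adduct instead of letting it bridge to unreacted 3.

Step 3
Reactants: 6 flopropione (2,4,6-trihydroxypropiophenone); 7 formaldehyde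
Product: 9 methylenebis(flopropione) (two flopropione rings joined C3–CH2–C3'), via hydroxymethylflopropione 8 (not isolated)
Conditions: 6 (4 equiv), 37% aq. HCHO (1 equiv), conc. HCl (cat.), EtOH/H2O, 40 °C; excess 6 recovered
Reagents that add atoms: formaldehyde C=O
Why: Acid-catalysed phenol–formaldehyde (novolac-type) condensation, in which hydroxymethylation of one flopropione and Friedel–Crafts alkylation of a second one by the resulting benzylic cation should give the diarylmethane, the fourfold excess of flopropione ensuring that the electrophile meets monomer instead of the dimer, whose rings each keep one free position.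

Step 4
Reactants: 9 methylenebis(flopropione); 5 Mannich base of 3-methylflopropione
Product: 12 all-aromatic tetramer (rings A–CH2–B–CH2–C–CH2–D; A and D are 2,4,6-trihydroxy-3-methyl-5-propanoylphenyl and B and C are 2,4,6-trihydroxy-5-propanoyl-1,3-phenylene), via o-quinone methide 10 (not isolated), via trimeric mono-adduct 11 (not isolated)
Conditions: 5 (2.2 equiv), 1,4-dioxane, 90 °C, Ar stream; then 1 M HCl wash
Reagents that add atoms: none
Why: Mannich-base (o-quinone methide) alkylation, in which thermal loss of dimethylamine from zwitterionic 5 gives o-quinone methide 10, which cannot add to itself on carbon because all its ring positions are substituted and should therefore be captured in a conjugate addition by the single free carbon of each ring of 9, first to trimer 11 and then to tetramer 12.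

Step 5
Reactants: 12 all-aromatic tetramer; 13 iodomethane
Product: 15 target compound CNP0541376.0 (rings B and C unchanged; rings A and D each a 2,6-dihydroxy-3,3-dimethyl-4-oxo-5-propanoylcyclohexa-1,5-dien-1-yl ring), via mono-methylated tetramer 14 (not isolated)
Conditions: NaOCH3 (8 equiv), CH3I (2.1 equiv, added slowly), degassed MeOH, 0 °C to rt, Ar; then 1 M HCl
Reagents that add atoms: iodomethane CI
Why: Methoxide converts every ring of 12 into a phloroglucinolate whose charge is shared by the ring carbons between the oxygens; the methyl-bearing carbon of each end ring attacks iodomethane in an SN2 step, the ring keeps the new sp3 carbon because no proton is left there to restore aromaticity, and acidification should give the enolised 6,6-dimethylcyclohexadienone, first on one end (14) and then on the other (15). The closest known reaction is the sodium methoxide/iodomethane conversion of monomeric 3-methyl-acylphloroglucinols into acylfilicinic acids, the laboratory counterpart of the biosynthetic C-methylation. No ring is closed and no stereocentre is created, since each new quaternary carbon carries two identical methyl groups. Three selectivities are needed: C- over O-alkylation, favoured by the hydrogen-bonding protic solvent and the soft electrophile; attack at the two methyl-bearing carbons instead of the six benzyl-bearing ring carbons (one on each end ring, two on each inner ring) or the acyl-bearing carbons, which rests on the small size of CH3 compared with an ArCH2 group flanked by ortho-oxygenated rings and on the conjugative deactivation of the acyl-bearing positions; and two methylations instead of more, which rests on the slow addition of 2.1 equiv of iodomethane and on each dearomatised ring being a vinylogous acid whose stabilised triketone enolate is a much poorer carbon nucleophile than the phloroglucinolate still present in 14. Low temperature and exclusion of air should hold back base-induced exchange of the methylene bridges and oxidation of the polyphenoxide.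

Compound list
1 | 2,4,6-trihydroxytoluene (2-methylphloroglucinol) | Cc1c(O)cc(O)cc1O | starting material
2 | propionyl chloride | CCC(=O)Cl | starting material
3 | 1-(2,4,6-trihydroxy-3-methylphenyl)propan-1-one (3-methylflopropione) | CCC(=O)c1c(O)c(C)c(O)cc1O | intermediate
4 | N,N,N',N'-tetramethylmethanediamine (bis(dimethylamino)methane) | CN(C)CN(C)C | starting material
5 | 1-{3-[(dimethylamino)methyl]-2,4,6-trihydroxy-5-methylphenyl}propan-1-one | CCC(=O)c1c(O)c(C)c(O)c(CN(C)C)c1O | intermediate
6 | flopropione (1-(2,4,6-trihydroxyphenyl)propan-1-one) | CCC(=O)c1c(O)cc(O)cc1O | starting material
7 | formaldehyde | C=O | starting material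
8 | 1-[2,4,6-trihydroxy-3-(hydroxymethyl)phenyl]propan-1-one | CCC(=O)c1c(O)cc(O)c(CO)c1O | intermediate (not isolated)
9 | methylenebis(flopropione), 1,1'-[methylenebis(2,4,6-trihydroxybenzene-3,1-diyl)]di(propan-1-one) | CCC(=O)c1c(O)cc(O)c(Cc2c(O)cc(O)c(C(=O)CC)c2O)c1O | intermediate
10 | 3,5-dihydroxy-4-methyl-6-methylidene-2-propanoylcyclohexa-2,4-dien-1-one (o-quinone methide) | CCC(=O)C1=C(O)C(C)=C(O)C(=C)C1=O | intermediate (not isolated)
11 | trimeric mono-adduct (ring A–CH2–ring B–CH2–ring C, ring C still bearing one ring hydrogen) | CCC(=O)c1c(O)c(C)c(O)c(Cc2c(O)c(Cc3c(O)cc(O)c(C(=O)CC)c3O)c(O)c(C(=O)CC)c2O)c1O | intermediate (not isolated)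
12 | all-aromatic tetramer with 3-methyl-propionylphloroglucinol end rings | CCC(=O)c1c(O)c(C)c(O)c(Cc2c(O)c(Cc3c(O)c(Cc4c(O)c(C)c(O)c(C(=O)CC)c4O)c(O)c(C(=O)CC)c3O)c(O)c(C(=O)CC)c2O)c1O | intermediate
13 | iodomethane | CI | starting material
14 | mono-methylated tetramer (one end ring a 6,6-dimethylcyclohexadienone, the other still aromatic) | CCC(=O)C1=C(O)C(Cc2c(O)c(Cc3c(O)c(Cc4c(O)c(C)c(O)c(C(=O)CC)c4O)c(O)c(C(=O)CC)c3O)c(O)c(C(=O)CC)c2O)=C(O)C(C)(C)C1=O | intermediate (not isolated)
15 | CNP0541376.0 (achiral; two inner propionylphloroglucinol rings, two terminal propionyl-6,6-dimethylcyclohexadienone rings, three CH2 bridges) | CCC(=O)C1=C(O)C(Cc2c(O)c(Cc3c(O)c(CC4=C(O)C(C)(C)C(=O)C(C(=O)CC)=C4O)c(O)c(C(=O)CC)c3O)c(O)c(C(=O)CC)c2O)=C(O)C(C)(C)C1=O | target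

Total step count: 5
Longest linear sequence: 4 steps (steps 1, 2, 4, 5); step 3 is a one-step branch.

Steps most likely to fail

1. Step 5. The risk is loss of site control in the alkylation: methylation at benzyl-bearing ring carbons, O-methylation or a third methylation, together with base-induced exchange of the methylene bridges, would give a mixture that cannot be resolved. The fallback moves the methylation to the monomer stage and sets out from compound 3. Sodium methoxide and iodomethane 13 in methanol should convert 3 into propionylfilicinic acid F1, which is separable from ring-methylated by-products through its higher acidity. Aminomethylation of F1 with aminal 4 should give the Mannich base of propionylfilicinic acid F2. Heating F2 (2.2 equiv) with dimer 9 in dioxane should alkylate both free ring carbons of 9 by the quinone-methide pathway of step 4 and comes back to the route at compound 15. Steps 1 and 3 are kept; steps 2, 4 and 5 are replaced.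

2. Step 4. The risk is stalling after the first alkylation at trimer 11, self-consumption of the quinone methide before it meets the hindered second site, and amine-induced exchange of the central bridge. The fallback reverses the roles of the partners and sets out from compound 9. Double aminomethylation of 9 with aminal 4 should give the bis-Mannich base of methylenebis(flopropione) F3. F3 is then heated with an excess (3 to 4 equiv) of 3, which has a single free position, cannot over-react and can therefore be used in excess to drive both alkylations. This comes back to the route at compound 12.

3. Step 3. The risk is over-condensation, in which the dimer continues to react with formaldehyde to trimers and higher oligomers that are hard to separate from 9. The fallback forms the central bridge last and sets out from compounds 5 and 6. Heating 5 with a fivefold excess of 6 in dioxane should give the unsymmetrical dimer F4, in which the methylated ring is fully substituted and the flopropione ring keeps one free position. Acid-catalysed condensation of two molecules of F4 with one of formaldehyde 7 can then only join these two positions. This bypasses compound 9 and step 4 and comes back to the route at compound 12.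

Further compounds
F1 | step 5 | propionylfilicinic acid (3,5-dihydroxy-4,4-dimethyl-2-propanoylcyclohexa-2,5-dien-1-one) | CCC(=O)C1=C(O)C=C(O)C(C)(C)C1=O
F2 | step 5 | Mannich base of propionylfilicinic acid (4-[(dimethylamino)methyl]-3,5-dihydroxy-6,6-dimethyl-2-propanoylcyclohexa-2,4-dien-1-one) | CCC(=O)C1=C(O)C(CN(C)C)=C(O)C(C)(C)C1=O
F3 | step 4 | bis-Mannich base of methylenebis(flopropione) (each ring bearing CH2NMe2 at its formerly free carbon) | CCC(=O)c1c(O)c(CN(C)C)c(O)c(Cc2c(O)c(CN(C)C)c(O)c(C(=O)CC)c2O)c1O
F4 | step 3 | unsymmetrical dimer, 1-[2,4,6-trihydroxy-3-methyl-5-(2,4,6-trihydroxy-3-propanoylbenzyl)phenyl]propan-1-one | CCC(=O)c1c(O)c(C)c(O)c(Cc2c(O)cc(O)c(C(=O)CC)c2O)c1O
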